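**Plan**

Retrosynthesis: target 1 is simplified by removing the C2 acetate and tying the cis C2/C3 diol into an acetonide, then cutting C12–C13 (B-alkyl Suzuki–Miyaura coupling), C9–C11 (acetylide addition to a C9 ketone) and the C8 methyl (enolate alkylation), and by restoring a hydroxyl at C1.
The ring-A ketol so obtained is cut at C4–C5 and C1–C10 in one operation, which leads back to 2-methylcyclohex-2-en-1-one 2 and a C1–C4 isopropenyl aldehyde made from 2,3-O-isopropylidene-D-erythronolactone 3.
Enabling feature: quaternary C4 (gem-dimethyl) is bonded to C5, quaternary C10 lies next to C9 (a ketone until the side chain is added), and the cis oxygens on C2 and C3 of ring A are the cis-diol of the lactone.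
Forward: the aldehyde is made from 3 in three steps; ring A is annulated onto ring B by radical conjugate addition and aldol; C1 is deoxygenated; the C8 methyl, then C11–C12 and C13–C16 are added; the diol is released and C2 is acetylated.
Stereochemistry: C2 and C3 come from D-erythronolactone; C5 from the dioxolane in the radical addition and C10 from the trans-selective aldol; C8 from equilibration; C9 from α-face attack anti to the axial C10 methyl; 13E from an (E)-enol triflate.

Key step: step 4

Remark: decalin carbons are numbered as in labdanes (ring A: C1–C5 and C10; ring B: C5–C10; side chain C11–C16 on C9); α is the face opposite the C10 methyl; in the SMILES of the iron enolate the acetylacetonate ligands on iron are left out.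

**Route**

Step 1
Reactants: 3 2,3-O-isopropylidene-D-erythronolactone
Product: 4 1-deoxy-3,4-O-isopropylidene-D-erythro-pent-2-ulofuranose (methyl lactol, both anomers)
Conditions: MeLi (1.05 equiv), THF, −78 °C; aq NH4Cl
Reagents that add atoms: methyllithium, [Li]C
Why: 1,2-addition of methyllithium to the γ-lactone at −78 °C should stop at the cyclic lithium hemiketalate, so the quench gives the methyl lactol with both dioxolane stereocentres untouched.

Step 2
Reactants: 4 1-deoxy-3,4-O-isopropylidene-D-erythro-pent-2-ulofuranose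
Product: 5 [(4R,5S)-2,2-dimethyl-5-(prop-1-en-2-yl)-1,3-dioxolan-4-yl]methanol
Conditions: Ph3PCH3Br (3 equiv), KOtBu (2.9 equiv), THF, 0 °C → rt
Reagents that add atoms: methyltriphenylphosphonium bromide, C[P+](c1ccccc1)(c1ccccc1)c1ccccc1.[Br-]
Why: Wittig methylenation acts on the open hydroxy-ketone tautomer of the lactol, as in olefinations of sugar lactols, and should give the 1,1-disubstituted alkene, the ylide being kept cold because the carbon α to the ketone (later C3) can epimerise.

Step 3
Reactants: 5 [(4R,5S)-2,2-dimethyl-5-(prop-1-en-2-yl)-1,3-dioxolan-4-yl]methanol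
Product: 6 (4S,5S)-2,2-dimethyl-5-(prop-1-en-2-yl)-1,3-dioxolane-4-carbaldehyde
Conditions: Dess–Martin periodinane, pyridine, CH2Cl2, 0 °C → rt; used crude
Reagents that add atoms: none
Why: Dess–Martin oxidation under pyridine buffering is neutral enough to give the α-alkoxy aldehyde without epimerising C2 or eliminating the β-alkoxy group.

Step 4
Reactants: 6 (4S,5S)-2,2-dimethyl-5-(prop-1-en-2-yl)-1,3-dioxolane-4-carbaldehyde; 2 2-methylcyclohex-2-en-1-one
Product: 8 1α-hydroxy-2α,3α-isopropylidenedioxy-4,4,10β-trimethyl-trans-decalin-9-one (5α-H), via iron enolate 7 (not isolated)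
Conditions: Fe(acac)3 (30 mol %), PhSiH3 (2.5 equiv), 2 (3 equiv), EtOH/(CH2OH)2, 0 °C → rt
Reagents that add atoms: none
Why: An iron hydride generated from Fe(acac)3 and PhSiH3 transfers a hydrogen atom to the CH2 terminus of the isopropenyl group of 6, the tertiary C4 radical adds to C5 of enone 2, and the α-keto radical is reduced by divalent iron to iron enolate 7, which attacks the C1 aldehyde, so that C4–C5 and C1–C10 form in one flask. The closest known reaction type is the HAT-initiated radical conjugate addition–aldol annulation of γ,δ-unsaturated aldehydes with cyclic enones (Giese addition followed by aldol). Ring A closes by a 6-(enolexo)-exo-trig aldol. C5 is set in the radical addition: in the rotamer with C3–H eclipsing a C4 methyl, C2 and its cis formyl group cover one lobe of the radical, so the enone should approach beside O3 with C10 anti to C3 and C6 over the small C3–H, which gives 5α-H, although this acyclic induction is the least secure element of the route. C10 is set in the aldol, where the reversible iron aldolate should settle in the trans-fused chair–chair ketol with the C10 methyl axial (β), and the iron-bridged closed transition state should place the C1 hydroxyl α (a centre erased in step 6, so either C1 epimer serves). The step needs hydrogen-atom transfer to the electron-rich 1,1-disubstituted alkene in preference to the enone and radical capture in preference to aldehyde reduction, which the alkene substitution pattern and the excess of 2 should secure.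

Step 5
Reactants: 8 1α-hydroxy-2α,3α-isopropylidenedioxy-4,4,10β-trimethyl-trans-decalin-9-one
Product: 9 1α-(imidazol-1-ylthiocarbonyloxy)-2α,3α-isopropylidenedioxy-4,4,10β-trimethyl-trans-decalin-9-one
Conditions: Im2C=S (3 equiv), DMAP (0.3 equiv), toluene, 90 °C
Reagents that add atoms: 1,1'-thiocarbonyldiimidazole, S=C(n1ccnc1)n1ccnc1
Why: DMAP-catalysed thioacylation of the axial C1 hydroxyl (first half of a Barton–McCombie deoxygenation) avoids a free alkoxide, which would open the β-hydroxy ketone by retro-aldol cleavage.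

Step 6
Reactants: 9 1α-(imidazol-1-ylthiocarbonyloxy)-2α,3α-isopropylidenedioxy-4,4,10β-trimethyl-trans-decalin-9-one
Product: 10 2α,3α-isopropylidenedioxy-4,4,10β-trimethyl-trans-decalin-9-one
Conditions: Bu3SnH (3 equiv), AIBN (0.2 equiv), toluene, 110 °C
Reagents that add atoms: none
Why: In this Barton–McCombie deoxygenation the tin radical adds to the thiocarbonyl group and the released secondary C1 radical is reduced by Bu3SnH, while the C9 carbonyl carbon lies in the nodal plane of that radical in the rigid trans-decalin, so acyl migration should not compete.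

Step 7
Reactants: 10 2α,3α-isopropylidenedioxy-4,4,10β-trimethyl-trans-decalin-9-one
Product: 13 2α,3α-isopropylidenedioxy-4,4,8α,10β-tetramethyl-trans-decalin-9-one, via lithium enolate 11 (not isolated), via 8β-methyl epimer 12 (not isolated)
Conditions: LiN(iPr)2 (1.1 equiv), THF, −78 °C; MeI, −78 → 0 °C; then NaOMe (cat.), MeOH, rt
Reagents that add atoms: iodomethane, CI
Why: Only C8 can be deprotonated because C10 is quaternary, so the enolate alkylation is regiospecific, and base equilibration should leave the methyl equatorial (8α) since the 8β epimer suffers a 1,3-diaxial clash with the C10 methyl.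

Step 8
Reactants: 13 2α,3α-isopropylidenedioxy-4,4,8α,10β-tetramethyl-trans-decalin-9-one
Product: 14 9α-ethynyl-2α,3α-isopropylidenedioxy-4,4,8α,10β-tetramethyl-trans-decalin-9β-ol
Conditions: HC≡CMgBr (4 equiv), THF, 0 → 40 °C; aq NH4Cl
Reagents that add atoms: ethynylmagnesium bromide, C#C[Mg]Br
Why: Small sp-hybridised Grignard reagents add to 2,2,6-trisubstituted cyclohexanones (1,2-addition), and the axial C10 methyl shields the β face, so attack should come from the α face (axial attack) and give the equatorial 9β hydroxyl and the 9α ethynyl group.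

Step 9
Reactants: 14 9α-ethynyl-2α,3α-isopropylidenedioxy-4,4,8α,10β-tetramethyl-trans-decalin-9β-ol
Product: 15 2α,3α-isopropylidenedioxy-4,4,8α,10β-tetramethyl-9α-vinyl-trans-decalin-9β-ol
Conditions: H2 (1 atm), Pd/CaCO3 poisoned with Pb(OAc)2 (Lindlar catalyst), quinoline, EtOAc, rt
Reagents that add atoms: none
Why: Lindlar semihydrogenation of a terminal tertiary propargylic alcohol should stop at the vinyl carbinol and touches no stereocentre.

Step 10
Reactants: 16 methyl acetoacetate
Product: 17 methyl (2E)-3-{[(trifluoromethyl)sulfonyl]oxy}but-2-enoate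
Conditions: aq Me4NOH, Tf2O, hexanes, 5 °C → rt
Reagents that add atoms: trifluoromethanesulfonic anhydride, O=S(=O)(OS(=O)(=O)C(F)(F)F)C(F)(F)F
Why: O-Triflation of the β-keto ester enolate with a non-coordinating tetramethylammonium counter-ion favours the non-chelated enolate and should give the (E)-enol triflate (stereoselective enol triflate formation).

Step 11
Reactants: 15 2α,3α-isopropylidenedioxy-4,4,8α,10β-tetramethyl-9α-vinyl-trans-decalin-9β-ol; 17 methyl (2E)-3-{[(trifluoromethyl)sulfonyl]oxy}but-2-enoate
Product: 19 methyl (2E)-5-(9β-hydroxy-2α,3α-isopropylidenedioxy-4,4,8α,10β-tetramethyl-trans-decalin-9α-yl)-3-methylpent-2-enoate, via B-alkyl-9-BBN borane 18 (not isolated)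
Conditions: 9-BBN (3 equiv), THF, 0 °C → rt; then 17, Pd(dppf)Cl2 (5 mol %), AsPh3, aq K3PO4, DMF, rt
Reagents that add atoms: none
Why: Anti-Markovnikov hydroboration of the vinyl group followed by B-alkyl Suzuki–Miyaura coupling joins C12 to C13 with retention of the triflate geometry, which fixes the 13E double bond.

Step 12
Reactants: 19 methyl (2E)-5-(9β-hydroxy-2α,3α-isopropylidenedioxy-4,4,8α,10β-tetramethyl-trans-decalin-9α-yl)-3-methylpent-2-enoate
Product: 20 methyl (2E)-3-methyl-5-(2α,3α,9β-trihydroxy-4,4,8α,10β-tetramethyl-trans-decalin-9α-yl)pent-2-enoate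
Conditions: AcOH/H2O (4:1), 45 °C
Reagents that add atoms: none
Why: Mild aqueous acid should hydrolyse the cis-fused acetonide (acetal hydrolysis) while the tertiary alcohol, the methyl ester and the enoate survive.

Step 13
Reactants: 20 methyl (2E)-3-methyl-5-(2α,3α,9β-trihydroxy-4,4,8α,10β-tetramethyl-trans-decalin-9α-yl)pent-2-enoate
Product: 1 methyl (2E)-5-[(1S,2R,4aS,6S,7R,8aS)-7-acetoxy-1,6-dihydroxy-2,5,5,8a-tetramethyldecahydronaphthalen-1-yl]-3-methylpent-2-enoate
Conditions: Ac2O (1.2 equiv), pyridine, CH2Cl2, 0 °C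
Reagents that add atoms: acetic anhydride, CC(=O)OC(C)=O
Why: Sterically controlled acetylation should take the equatorial C2 hydroxyl only, because the C3 hydroxyl is axial and neopentyl (next to the gem-dimethyl carbon) and the C9 hydroxyl is tertiary.

**Compound list**

1 | methyl (2E)-5-[(1S,2R,4aS,6S,7R,8aS)-7-acetoxy-1,6-dihydroxy-2,5,5,8a-tetramethyldecahydronaphthalen-1-yl]-3-methylpent-2-enoate (2α-OAc, 3α-OH, 8α-Me, 9β-OH, 13E) | COC(=O)/C=C(\C)CC[C@]1(O)[C@H](C)CC[C@H]2C(C)(C)[C@H](O)[C@H](OC(C)=O)C[C@@]21C | target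
2 | 2-methylcyclohex-2-en-1-one | CC1=CCCCC1=O | starting material
3 | 2,3-O-isopropylidene-D-erythronolactone | O=C1[C@@H]2OC(C)(C)O[C@@H]2CO1 | starting material
4 | 1-deoxy-3,4-O-isopropylidene-D-erythro-pent-2-ulofuranose (methyl lactol, anomers) | CC1(O)[C@@H]2OC(C)(C)O[C@@H]2CO1 | intermediate
5 | [(4R,5S)-2,2-dimethyl-5-(prop-1-en-2-yl)-1,3-dioxolan-4-yl]methanol | CC(=C)[C@@H]1OC(C)(C)O[C@@H]1CO | intermediate
6 | (4S,5S)-2,2-dimethyl-5-(prop-1-en-2-yl)-1,3-dioxolane-4-carbaldehyde | CC(=C)[C@@H]1OC(C)(C)O[C@@H]1C=O | intermediate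
7 | iron C9-enolate of the C4–C5 conjugate adduct (5α-H, C1 formyl group still free) | [Fe]OC1=C(C)[C@@H](CCC1)C(C)(C)[C@@H]1OC(C)(C)O[C@@H]1C=O | intermediate (not isolated)
8 | 1α-hydroxy-2α,3α-isopropylidenedioxy-4,4,10β-trimethyl-trans-decalin-9-one | O=C1CCC[C@H]2C(C)(C)[C@@H]3OC(C)(C)O[C@@H]3[C@H](O)[C@@]21C | intermediate
9 | 1α-(imidazol-1-ylthiocarbonyloxy)-2α,3α-isopropylidenedioxy-4,4,10β-trimethyl-trans-decalin-9-one | O=C1CCC[C@H]2C(C)(C)[C@@H]3OC(C)(C)O[C@@H]3[C@H](OC(=S)n4ccnc4)[C@@]21C | intermediate
10 | 2α,3α-isopropylidenedioxy-4,4,10β-trimethyl-trans-decalin-9-one | O=C1CCC[C@H]2C(C)(C)[C@@H]3OC(C)(C)O[C@@H]3C[C@@]21C | intermediate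
11 | lithium C8-enolate of 10 | [Li]OC1=CCC[C@H]2C(C)(C)[C@@H]3OC(C)(C)O[C@@H]3C[C@@]21C | intermediate (not isolated)
12 | 2α,3α-isopropylidenedioxy-4,4,8β,10β-tetramethyl-trans-decalin-9-one (8β-methyl epimer) | O=C1[C@@H](C)CC[C@H]2C(C)(C)[C@@H]3OC(C)(C)O[C@@H]3C[C@@]21C | intermediate (not isolated)
13 | 2α,3α-isopropylidenedioxy-4,4,8α,10β-tetramethyl-trans-decalin-9-one | O=C1[C@H](C)CC[C@H]2C(C)(C)[C@@H]3OC(C)(C)O[C@@H]3C[C@@]21C | intermediate
14 | 9α-ethynyl-2α,3α-isopropylidenedioxy-4,4,8α,10β-tetramethyl-trans-decalin-9β-ol | C#C[C@]1(O)[C@H](C)CC[C@H]2C(C)(C)[C@@H]3OC(C)(C)O[C@@H]3C[C@@]21C | intermediate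
15 | 2α,3α-isopropylidenedioxy-4,4,8α,10β-tetramethyl-9α-vinyl-trans-decalin-9β-ol | C=C[C@]1(O)[C@H](C)CC[C@H]2C(C)(C)[C@@H]3OC(C)(C)O[C@@H]3C[C@@]21C | intermediate
16 | methyl acetoacetate | COC(=O)CC(C)=O | starting material
17 | methyl (2E)-3-{[(trifluoromethyl)sulfonyl]oxy}but-2-enoate | COC(=O)/C=C(\C)OS(=O)(=O)C(F)(F)F | intermediate
18 | 9-[2-(9β-hydroxy-2α,3α-isopropylidenedioxy-4,4,8α,10β-tetramethyl-trans-decalin-9α-yl)ethyl]-9-borabicyclo[3.3.1]nonane | B1(C2CCCC1CCC2)CC[C@]3(O)[C@H](C)CC[C@H]4C(C)(C)[C@@H]5OC(C)(C)O[C@@H]5C[C@@]43C | intermediate (not isolated)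
19 | methyl (2E)-5-(9β-hydroxy-2α,3α-isopropylidenedioxy-4,4,8α,10β-tetramethyl-trans-decalin-9α-yl)-3-methylpent-2-enoate | COC(=O)/C=C(\C)CC[C@]1(O)[C@H](C)CC[C@H]2C(C)(C)[C@@H]3OC(C)(C)O[C@@H]3C[C@@]21C | intermediate
20 | methyl (2E)-3-methyl-5-(2α,3α,9β-trihydroxy-4,4,8α,10β-tetramethyl-trans-decalin-9α-yl)pent-2-enoate | COC(=O)/C=C(\C)CC[C@]1(O)[C@H](C)CC[C@H]2C(C)(C)[C@H](O)[C@H](O)C[C@@]21C | intermediate

**Step count and risks**

Total step count: 13. Longest linear sequence: 12 steps (steps 1–9 and 11–13, from 3); step 10 is a one-step side branch.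

Steps most likely to fail:

1. Step 4. The dioxolane stereocentre is remote from the reacting enone carbon and may not distinguish the two faces of the enone (poor facial selectivity at C5). A wrong C5 configuration cannot be repaired later, and in the least favourable case half of the material is lost as the C5 epimer. The fallback moves the control element onto the acceptor ring; it sets out from 6 and returns to the route at 8. Commercial (R)-carvone is epoxidised at its isopropenyl group (mCPBA, CH2Cl2, 0 °C) to (5R)-2-methyl-5-(2-methyloxiran-2-yl)cyclohex-2-en-1-one F1, which no longer carries an alkene open to hydrogen-atom transfer. Annulation of 6 with F1 under the conditions of step 4 should give the 7α-(2-methyloxiranyl) ketol F2, the radical entering trans to the ring substituent as in conjugate additions to 5-substituted cyclohexenones, so that C5 is fixed by the ring. Deoxygenation of the epoxide (MeReO3 cat., PPh3) should give the 7α-isopropenyl ketol F3. Ozonolysis in MeOH followed by FeSO4·7H2O and PhSH then excises the isopropenyl group: divalent iron cleaves the α-methoxy hydroperoxide, the alkoxy radical loses methyl acetate and the C7 radical takes hydrogen from the thiol, giving 8.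

2. Step 5. Acylation of the hindered axial C1 hydroxyl may be slower than retro-aldol opening of the β-hydroxy ketone under the warm, mildly basic conditions (loss of ring A). The fallback removes the ketone before the deoxygenation; it sets out from 8 and returns at 10. Reduction with NaBH4 (MeOH, 0 °C) should give the 1α,9β-diol F4. The equatorial 9β hydroxyl is silylated selectively (TBSOTf, 2,6-lutidine, −78 °C) to the 9β-silyl ether F5. The C1 alkoxide, which can no longer fragment, is converted into the S-methyl xanthate F6 (NaH, CS2, then MeI) and reduced (Bu3SnH, AIBN, toluene, 110 °C) to the 1-deoxy silyl ether F7. Bu4NF releases the 9β-alcohol F8, and Dess–Martin oxidation gives 10.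

3. Step 11. Transmetalation of the hindered, oxygen-bound alkylborane may be slow, so that base-induced elimination or hydrolysis of the enol triflate and erosion of the E geometry compete.

**Further compounds**

F1 | step 4 | (5R)-2-methyl-5-(2-methyloxiran-2-yl)cyclohex-2-en-1-one (epoxide epimers) | CC1=CC[C@H](CC1=O)C2(C)CO2
F2 | step 4 | 1α-hydroxy-2α,3α-isopropylidenedioxy-4,4,10β-trimethyl-7α-(2-methyloxiran-2-yl)-trans-decalin-9-one | O=C1C[C@H](C2(C)CO2)C[C@H]3C(C)(C)[C@@H]4OC(C)(C)O[C@@H]4[C@H](O)[C@@]31C
F3 | step 4 | 1α-hydroxy-2α,3α-isopropylidenedioxy-4,4,10β-trimethyl-7α-(prop-1-en-2-yl)-trans-decalin-9-one | O=C1C[C@H](C(C)=C)C[C@H]3C(C)(C)[C@@H]4OC(C)(C)O[C@@H]4[C@H](O)[C@@]31C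
F4 | step 5 | 2α,3α-isopropylidenedioxy-4,4,10β-trimethyl-trans-decalin-1α,9β-diol | O[C@H]1CCC[C@H]2C(C)(C)[C@@H]3OC(C)(C)O[C@@H]3[C@H](O)[C@@]21C
F5 | step 5 | 9β-(tert-butyldimethylsilyloxy)-2α,3α-isopropylidenedioxy-4,4,10β-trimethyl-trans-decalin-1α-ol | CC(C)(C)[Si](C)(C)O[C@H]1CCC[C@H]2C(C)(C)[C@@H]3OC(C)(C)O[C@@H]3[C@H](O)[C@@]21C
F6 | step 5 | O-[9β-(tert-butyldimethylsilyloxy)-2α,3α-isopropylidenedioxy-4,4,10β-trimethyl-trans-decalin-1α-yl] S-methyl dithiocarbonate | CC(C)(C)[Si](C)(C)O[C@H]1CCC[C@H]2C(C)(C)[C@@H]3OC(C)(C)O[C@@H]3[C@H](OC(=S)SC)[C@@]21C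
F7 | step 5 | 9β-(tert-butyldimethylsilyloxy)-2α,3α-isopropylidenedioxy-4,4,10β-trimethyl-trans-decalin | CC(C)(C)[Si](C)(C)O[C@H]1CCC[C@H]2C(C)(C)[C@@H]3OC(C)(C)O[C@@H]3C[C@@]21C
F8 | step 5 | 2α,3α-isopropylidenedioxy-4,4,10β-trimethyl-trans-decalin-9β-ol | O[C@H]1CCC[C@H]2C(C)(C)[C@@H]3OC(C)(C)O[C@@H]3C[C@@]21C
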